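**Retrosynthetic overview**

1. Target 21 ⇐ anti-selective zinc-chelate reduction of α-hydroxy ketone 20 (C1' relayed from C2'); 20 ⇐ aryllithium from bromide 15 + (S)-lactic Weinreb amide 17 (C2' bought).
2. The C3 methyl of 15 ⇐ the ester carbon of 12 (LiAlH4, TsCl, LiEt3BH).
3. Dihydrofuran ring of 12 ⇐ oxidative 1,2-aryl-shift ring contraction of (2S)-flavanone 9: the six-membered pyranone ring O1–C2–C3–C4–C4a–C8a expels C4 as an exocyclic ester carbon and becomes the five-membered ring O1–C2–C3–C3a–C7a, with C3 set trans to C2.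
4. Enabling feature: the C4 ketone, enolisable towards C3H2 and bonded to aromatic carbon C4a, which lies ortho to the ring oxygen O1 and is the migrating terminus. 9 ⇐ Rh-catalysed asymmetric 1,4-arylation of chromone 4 with boronic acid 8 (C2 set by catalysis).
5. Ring order: both benzene rings are bought; the pyranone ring is made in step 2 and contracted to the dihydrofuran ring in step 6.

Key step: step 6

Remark: the target is read as the (2S,3S)-trans-dihydrobenzofuran carrying a (1R,2S)-erythro diol; in step 5 the (S) ligand antipode is assigned by analogy with Rh/biaryl-bisphosphine additions to cyclic enones, and the (R) ligand would be taken if the first run showed the opposite sense.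

**Route**

Step 1
Reactants: 1 1-(2-hydroxy-3-methoxyphenyl)ethan-1-one
Product: 2 1-(5-bromo-2-hydroxy-3-methoxyphenyl)ethan-1-one
Conditions: NBS (1.05 equiv), MeCN, 0 °C to rt
Reagents that add atoms: N-bromosuccinimide, O=C1CCC(=O)N1Br
Why: Electrophilic aromatic bromination should go para to the phenol OH (C5), which is also meta to the deactivating acetyl group.

Step 2
Reactants: 2 1-(5-bromo-2-hydroxy-3-methoxyphenyl)ethan-1-one
Product: 4 6-bromo-8-methoxy-4H-chromen-4-one, via enaminone 3 (not isolated)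
Conditions: Me2NCH(OMe)2, toluene, 100 °C; then conc. HCl, CH2Cl2, 40 °C
Reagents that add atoms: N,N-dimethylformamide dimethyl acetal, CN(C)C(OC)OC
Why: Enaminone condensation followed by acid-mediated oxa-Michael addition and loss of dimethylamine is the standard chromone synthesis from 2'-hydroxyacetophenones.

Step 3
Reactants: 5 2,3-dimethoxyphenol
Product: 6 (2,3-dimethoxyphenoxy)tri(propan-2-yl)silane
Conditions: TIPSCl, imidazole, DMF, rt
Reagents that add atoms: chlorotri(propan-2-yl)silane, CC(C)[Si](Cl)(C(C)C)C(C)C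
Why: Phenol silylation; the TIPS ether should tolerate acid, hydride and organolithium steps and, unlike a benzyl ether, offers no second arene to the borylation.

Step 4
Reactants: 6 (2,3-dimethoxyphenoxy)tri(propan-2-yl)silane
Product: 8 [3,4-dimethoxy-5-(triisopropylsilyloxy)phenyl]boronic acid, via pinacol boronate 7 (not isolated)
Conditions: [Ir(OMe)(cod)]2 (1.5 mol%), dtbpy (3 mol%), B2pin2, THF, 80 °C; then NaIO4, 1 M HCl, THF/H2O, rt
Reagents that add atoms: bis(pinacolato)diboron, CC1(C)OB(OC1(C)C)B1OC(C)(C)C(C)(C)O1; water, O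
Why: Sterically controlled Ir-catalysed C–H borylation should hit C5, the only C–H not ortho to a substituent of the 1,2,3-trisubstituted arene, and periodate cleavage of the pinacol releases the boronic acid in the same pot.

Step 5
Reactants: 4 6-bromo-8-methoxy-4H-chromen-4-one; 8 [3,4-dimethoxy-5-(triisopropylsilyloxy)phenyl]boronic acid
Product: 9 (2S)-6-bromo-2-[3,4-dimethoxy-5-(triisopropylsilyloxy)phenyl]-8-methoxy-2,3-dihydro-4H-chromen-4-one
Conditions: [Rh(OH)(cod)]2 (1.5 mol%), (S)-MeO-F12-BIPHEP (3.3 mol%), 8 (1.5 equiv), CH2Cl2/H2O 10:1, 20 °C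
Reagents that add atoms: none
Why: Rh-catalysed asymmetric 1,4-addition of an arylboronic acid to a chromone (Hayashi–Miyaura type) should set C2 by catalyst-controlled aryl insertion across C2=C3, and the neutral, low-temperature medium should avoid retro-oxa-Michael racemisation of the flavanone.

Step 6
Reactants: 9 (2S)-6-bromo-2-[3,4-dimethoxy-5-(triisopropylsilyloxy)phenyl]-8-methoxy-2,3-dihydro-4H-chromen-4-one
Product: 12 methyl (2S,3S)-5-bromo-2-[3,4-dimethoxy-5-(triisopropylsilyloxy)phenyl]-7-methoxy-2,3-dihydro-1-benzofuran-3-carboxylate, via enol ether 10 (not isolated), via ortho ester 11 (not isolated)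
Conditions: PhI(OAc)2 (1.3 equiv), conc. H2SO4 (cat.), HC(OMe)3, 0 °C to rt, dark; H2O quench, then NaHCO3
Reagents that add atoms: trimethyl orthoformate, COC(OC)OC; water, O
Why: Acid and orthoformate should convert the C4 ketone into enol ether 10, PhI(OAc)2 should attack C3 anti to the equatorial C2 aryl group while methanol adds at C4, and the C4–C4a bond, antiperiplanar to the equatorial C3–I bond, should then migrate to C3 as PhI departs, leaving a dimethoxycarbenium ion at C4 that is trapped as ortho ester 11 and hydrolysed to ester 12 on work-up. The closest known reaction type is the hypervalent-iodine (or thallium(III)) oxidative ring contraction of flavanones to trans-2-aryl-2,3-dihydrobenzofuran-3-carboxylates. The five-membered ring O1–C2–C3–C3a–C7a is not closed by cyclisation but arises from the six-membered pyranone ring by the 1,2-shift of aryl carbon C4a from C4 to C3, with C4 expelled as the exocyclic ester carbon. C2 is not touched and keeps its configuration; C3 is controlled by C2, because iodination anti to the aryl group followed by migration with inversion at C3 should place the ester trans to the aryl group. The step needs migration of C4a in preference to the 2-aryl group (isoflavone pathway), to O1 and to simple dehydrogenation; the trans-diequatorial iodane aligns only ring bonds with C3–I, C4a is activated by the ortho ring oxygen, and the two methoxy groups stabilise the cation left at C4.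

Step 7
Reactants: 12 methyl (2S,3S)-5-bromo-2-[3,4-dimethoxy-5-(triisopropylsilyloxy)phenyl]-7-methoxy-2,3-dihydro-1-benzofuran-3-carboxylate
Product: 13 [(2S,3R)-5-bromo-2-[3,4-dimethoxy-5-(triisopropylsilyloxy)phenyl]-7-methoxy-2,3-dihydro-1-benzofuran-3-yl]methanol
Conditions: LiAlH4, THF, 0 °C
Reagents that add atoms: none
Why: Ester reduction with LiAlH4 at 0 °C should be faster than enolisation and should leave the aryl bromide and the aryl silyl ether intact (the descriptor at C3 changes only by CIP priority).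

Step 8
Reactants: 13 [(2S,3R)-5-bromo-2-[3,4-dimethoxy-5-(triisopropylsilyloxy)phenyl]-7-methoxy-2,3-dihydro-1-benzofuran-3-yl]methanol
Product: 14 [(2S,3R)-5-bromo-2-[3,4-dimethoxy-5-(triisopropylsilyloxy)phenyl]-7-methoxy-2,3-dihydro-1-benzofuran-3-yl]methyl 4-methylbenzenesulfonate
Conditions: TsCl, Et3N, DMAP (cat.), CH2Cl2, 0 °C to rt
Reagents that add atoms: 4-methylbenzenesulfonyl chloride, Cc1ccc(cc1)S(Cl)(=O)=O
Why: Sulfonylation of the primary alcohol under non-ionising conditions activates the one-carbon handle without touching either stereocentre.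

Step 9
Reactants: 14 [(2S,3R)-5-bromo-2-[3,4-dimethoxy-5-(triisopropylsilyloxy)phenyl]-7-methoxy-2,3-dihydro-1-benzofuran-3-yl]methyl 4-methylbenzenesulfonate
Product: 15 (2S,3S)-5-bromo-2-[3,4-dimethoxy-5-(triisopropylsilyloxy)phenyl]-7-methoxy-3-methyl-2,3-dihydro-1-benzofuran
Conditions: LiEt3BH, THF, 0 °C to rt
Reagents that add atoms: none
Why: SN2 hydride displacement of the primary tosylate by Super-Hydride in THF should outrun elimination and aryl-assisted ring expansion and should not reduce the aryl bromide, so the extruded ring carbon ends as the C3 methyl group.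

Step 10
Reactants: 16 ethyl (2S)-2-[(tert-butyldimethylsilyl)oxy]propanoate
Product: 17 (2S)-2-[(tert-butyldimethylsilyl)oxy]-N-methoxy-N-methylpropanamide
Conditions: MeNH(OMe)·HCl, i-PrMgCl, THF, −20 °C
Reagents that add atoms: N,O-dimethylhydroxylamine hydrochloride, CNOC.Cl
Why: Aminolysis of the ester by the magnesium amide of N,O-dimethylhydroxylamine (Weinreb amide formation) proceeds at low temperature without enolisation of the lactate stereocentre.

Step 11
Reactants: 15 (2S,3S)-5-bromo-2-[3,4-dimethoxy-5-(triisopropylsilyloxy)phenyl]-7-methoxy-3-methyl-2,3-dihydro-1-benzofuran; 17 (2S)-2-[(tert-butyldimethylsilyl)oxy]-N-methoxy-N-methylpropanamide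
Product: 19 (2S)-2-[(tert-butyldimethylsilyl)oxy]-1-[(2S,3S)-2-[3,4-dimethoxy-5-(triisopropylsilyloxy)phenyl]-7-methoxy-3-methyl-2,3-dihydro-1-benzofuran-5-yl]propan-1-one, via aryllithium 18 (not isolated)
Conditions: n-BuLi (1.05 equiv), THF, −78 °C; then 17 (1.2 equiv), −78 to −40 °C; aq. NH4Cl
Reagents that add atoms: none
Why: Bromine–lithium exchange is much faster than deprotonation at C2, and Weinreb acylation stops at the ketone through the chelated tetrahedral adduct, so the bought C2' centre is carried over unchanged.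

Step 12
Reactants: 19 (2S)-2-[(tert-butyldimethylsilyl)oxy]-1-[(2S,3S)-2-[3,4-dimethoxy-5-(triisopropylsilyloxy)phenyl]-7-methoxy-3-methyl-2,3-dihydro-1-benzofuran-5-yl]propan-1-one
Product: 20 (2S)-2-hydroxy-1-[(2S,3S)-2-(3-hydroxy-4,5-dimethoxyphenyl)-7-methoxy-3-methyl-2,3-dihydro-1-benzofuran-5-yl]propan-1-one
Conditions: TBAF (2.5 equiv), AcOH (2.5 equiv), THF, 0 °C
Reagents that add atoms: none
Why: Fluoride cleaves both silyl ethers, and buffering with acetic acid should suppress base-induced enolisation of the α-hydroxy aryl ketone.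

Step 13
Reactants: 20 (2S)-2-hydroxy-1-[(2S,3S)-2-(3-hydroxy-4,5-dimethoxyphenyl)-7-methoxy-3-methyl-2,3-dihydro-1-benzofuran-5-yl]propan-1-one
Product: 21 (1R,2S)-1-[(2S,3S)-2-(3-hydroxy-4,5-dimethoxyphenyl)-7-methoxy-3-methyl-2,3-dihydro-1-benzofuran-5-yl]propane-1,2-diol
Conditions: Zn(BH4)2 (3 equiv), Et2O/THF, −30 to 0 °C; aq. NH4Cl
Reagents that add atoms: none
Why: Chelation-controlled (Cram-chelate) reduction: zinc bridges the carbonyl and the α-oxygen, hydride is delivered to the face opposite the C2' methyl group, and the 1,2-anti (erythro) diol with (1R) configuration should result from the (2S) centre.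

**Compound list**

1 | 1-(2-hydroxy-3-methoxyphenyl)ethan-1-one | CC(=O)c1cccc(OC)c1O | starting material
2 | 1-(5-bromo-2-hydroxy-3-methoxyphenyl)ethan-1-one | CC(=O)c1cc(Br)cc(OC)c1O | intermediate
3 | (E)-1-(5-bromo-2-hydroxy-3-methoxyphenyl)-3-(dimethylamino)prop-2-en-1-one | CN(C)/C=C/C(=O)c1cc(Br)cc(OC)c1O | intermediate
4 | 6-bromo-8-methoxy-4H-chromen-4-one | O=c1ccoc2c(OC)cc(Br)cc12 | intermediate
5 | 2,3-dimethoxyphenol | COc1cccc(O)c1OC | starting material
6 | (2,3-dimethoxyphenoxy)tri(propan-2-yl)silane | COc1cccc(O[Si](C(C)C)(C(C)C)C(C)C)c1OC | intermediate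
7 | 2-[3,4-dimethoxy-5-(triisopropylsilyloxy)phenyl]-4,4,5,5-tetramethyl-1,3,2-dioxaborolane | COc1cc(B2OC(C)(C)C(C)(C)O2)cc(O[Si](C(C)C)(C(C)C)C(C)C)c1OC | intermediate
8 | [3,4-dimethoxy-5-(triisopropylsilyloxy)phenyl]boronic acid | COc1cc(B(O)O)cc(O[Si](C(C)C)(C(C)C)C(C)C)c1OC | intermediate
9 | (2S)-6-bromo-2-[3,4-dimethoxy-5-(triisopropylsilyloxy)phenyl]-8-methoxy-2,3-dihydro-4H-chromen-4-one | COc1cc([C@@H]2CC(=O)c3cc(Br)cc(OC)c3O2)cc(O[Si](C(C)C)(C(C)C)C(C)C)c1OC | intermediate
10 | (2S)-6-bromo-2-[3,4-dimethoxy-5-(triisopropylsilyloxy)phenyl]-4,8-dimethoxy-2H-chromene | COc1cc([C@@H]2C=C(OC)c3cc(Br)cc(OC)c3O2)cc(O[Si](C(C)C)(C(C)C)C(C)C)c1OC | intermediate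
11 | (2S,3S)-5-bromo-2-[3,4-dimethoxy-5-(triisopropylsilyloxy)phenyl]-7-methoxy-3-(trimethoxymethyl)-2,3-dihydro-1-benzofuran | COc1cc([C@H]2Oc3c(OC)cc(Br)cc3[C@@H]2C(OC)(OC)OC)cc(O[Si](C(C)C)(C(C)C)C(C)C)c1OC | intermediate
12 | methyl (2S,3S)-5-bromo-2-[3,4-dimethoxy-5-(triisopropylsilyloxy)phenyl]-7-methoxy-2,3-dihydro-1-benzofuran-3-carboxylate | COc1cc([C@H]2Oc3c(OC)cc(Br)cc3[C@@H]2C(=O)OC)cc(O[Si](C(C)C)(C(C)C)C(C)C)c1OC | intermediate
13 | [(2S,3R)-5-bromo-2-[3,4-dimethoxy-5-(triisopropylsilyloxy)phenyl]-7-methoxy-2,3-dihydro-1-benzofuran-3-yl]methanol | COc1cc([C@H]2Oc3c(OC)cc(Br)cc3[C@@H]2CO)cc(O[Si](C(C)C)(C(C)C)C(C)C)c1OC | intermediate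
14 | [(2S,3R)-5-bromo-2-[3,4-dimethoxy-5-(triisopropylsilyloxy)phenyl]-7-methoxy-2,3-dihydro-1-benzofuran-3-yl]methyl 4-methylbenzenesulfonate | COc1cc([C@H]2Oc3c(OC)cc(Br)cc3[C@@H]2COS(=O)(=O)c4ccc(C)cc4)cc(O[Si](C(C)C)(C(C)C)C(C)C)c1OC | intermediate
15 | (2S,3S)-5-bromo-2-[3,4-dimethoxy-5-(triisopropylsilyloxy)phenyl]-7-methoxy-3-methyl-2,3-dihydro-1-benzofuran | COc1cc([C@H]2Oc3c(OC)cc(Br)cc3[C@@H]2C)cc(O[Si](C(C)C)(C(C)C)C(C)C)c1OC | intermediate
16 | ethyl (2S)-2-[(tert-butyldimethylsilyl)oxy]propanoate | CCOC(=O)[C@H](C)O[Si](C)(C)C(C)(C)C | starting material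
17 | (2S)-2-[(tert-butyldimethylsilyl)oxy]-N-methoxy-N-methylpropanamide | CON(C)C(=O)[C@H](C)O[Si](C)(C)C(C)(C)C | intermediate
18 | [(2S,3S)-2-[3,4-dimethoxy-5-(triisopropylsilyloxy)phenyl]-7-methoxy-3-methyl-2,3-dihydro-1-benzofuran-5-yl]lithium | COc1cc([C@H]2Oc3c(OC)cc([Li])cc3[C@@H]2C)cc(O[Si](C(C)C)(C(C)C)C(C)C)c1OC | intermediate
19 | (2S)-2-[(tert-butyldimethylsilyl)oxy]-1-[(2S,3S)-2-[3,4-dimethoxy-5-(triisopropylsilyloxy)phenyl]-7-methoxy-3-methyl-2,3-dihydro-1-benzofuran-5-yl]propan-1-one | COc1cc([C@H]2Oc3c(OC)cc(C(=O)[C@H](C)O[Si](C)(C)C(C)(C)C)cc3[C@@H]2C)cc(O[Si](C(C)C)(C(C)C)C(C)C)c1OC | intermediate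
20 | (2S)-2-hydroxy-1-[(2S,3S)-2-(3-hydroxy-4,5-dimethoxyphenyl)-7-methoxy-3-methyl-2,3-dihydro-1-benzofuran-5-yl]propan-1-one | COc1cc([C@H]2Oc3c(OC)cc(C(=O)[C@H](C)O)cc3[C@@H]2C)cc(O)c1OC | intermediate
21 | (1R,2S)-1-[(2S,3S)-2-(3-hydroxy-4,5-dimethoxyphenyl)-7-methoxy-3-methyl-2,3-dihydro-1-benzofuran-5-yl]propane-1,2-diol | COc1cc([C@H]2Oc3c(OC)cc([C@@H](O)[C@H](C)O)cc3[C@@H]2C)cc(O)c1OC | target

**Summary**

Total step count: 13. Longest linear sequence: 10 steps (steps 1, 2, 5, 6, 7, 8, 9, 11, 12, 13; the branch through steps 3 and 4 is equally long).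

Steps most likely to fail:

Step 6 (key ring contraction). The electron-rich 2-aryl group may migrate instead of C4a (isoflavone pathway), the flavanone may simply be dehydrogenated, the aryl silyl ether may be lost in the acidic medium, or acid-induced ring opening may erode the C2 configuration. The fallback keeps the ring contraction but changes its mechanism to a Wolff rearrangement, setting out from 9. LiHMDS in THF at −78 °C followed by 2,2,2-trifluoroethyl trifluoroacetate would give the 3-trifluoroacetyl flavanone F1. Detrifluoroacetylative diazo transfer (MsN3, Et3N, H2O, MeCN) would give the 3-diazoflavanone F2. Irradiation in methanol would move C4a from C4 to the C3 carbene and trap the ketene as the methyl ester, expected as trans ester 12 mixed with the cis ester F3. NaOMe in MeOH would equilibrate F3 to the trans isomer, and the route is rejoined at 12.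

Step 5 (asymmetric 1,4-arylation). Facial selectivity may be insufficient or of the opposite sense with this hindered, electron-rich boronic acid, protodeboronation may outpace transmetalation, or partial ring opening of the product may lower its enantiopurity. The fallback replaces asymmetric C–C bond formation by resolution, setting out from 4 and 8. An achiral Pd(II)/2,2'-bipyridine-catalysed 1,4-addition would give the racemic flavanone F4. Kinetic resolution by asymmetric transfer hydrogenation (Cp*Rh–TsDPEN, HCO2H/Et3N, antipode chosen so that the 2R ketone reacts) would reduce the unwanted enantiomer to the cis-flavan-4-ol F5, which is removed by chromatography, leaving the (2S)-ketone; the route is rejoined at 9.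

Step 13 (chelation-controlled reduction). Hydride delivery may show poor facial selectivity if the zinc chelate is incomplete in the presence of the free phenol, and the free α-hydroxy ketone may partly enolise before it is reduced. The fallback replaces substrate control by reagent control and avoids the free hydroxy ketone, setting out from 19. Oxazaborolidine-catalysed reduction ((R)-Me-CBS expected if the aryl group acts as the large substituent, BH3·SMe2, THF) would give the silyl-protected anti alcohol F6. TBAF would then remove both silyl groups, and the route is rejoined at 21.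

**Further compounds**

F1 | step 6 | (2S)-6-bromo-2-[3,4-dimethoxy-5-(triisopropylsilyloxy)phenyl]-8-methoxy-3-(trifluoroacetyl)-2,3-dihydro-4H-chromen-4-one | COc1cc([C@@H]2C(C(=O)C(F)(F)F)C(=O)c3cc(Br)cc(OC)c3O2)cc(O[Si](C(C)C)(C(C)C)C(C)C)c1OC
F2 | step 6 | (2R)-6-bromo-3-diazo-2-[3,4-dimethoxy-5-(triisopropylsilyloxy)phenyl]-8-methoxy-2,3-dihydro-4H-chromen-4-one | COc1cc([C@@H]2C(=[N+]=[N-])C(=O)c3cc(Br)cc(OC)c3O2)cc(O[Si](C(C)C)(C(C)C)C(C)C)c1OC
F3 | step 6 | methyl (2S,3R)-5-bromo-2-[3,4-dimethoxy-5-(triisopropylsilyloxy)phenyl]-7-methoxy-2,3-dihydro-1-benzofuran-3-carboxylate (cis ester) | COc1cc([C@H]2Oc3c(OC)cc(Br)cc3[C@H]2C(=O)OC)cc(O[Si](C(C)C)(C(C)C)C(C)C)c1OC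
F4 | step 5 | racemic 6-bromo-2-[3,4-dimethoxy-5-(triisopropylsilyloxy)phenyl]-8-methoxy-2,3-dihydro-4H-chromen-4-one | COc1cc(C2CC(=O)c3cc(Br)cc(OC)c3O2)cc(O[Si](C(C)C)(C(C)C)C(C)C)c1OC
F5 | step 5 | (2R,4R)-6-bromo-2-[3,4-dimethoxy-5-(triisopropylsilyloxy)phenyl]-8-methoxy-3,4-dihydro-2H-chromen-4-ol | COc1cc([C@H]2C[C@@H](O)c3cc(Br)cc(OC)c3O2)cc(O[Si](C(C)C)(C(C)C)C(C)C)c1OC
F6 | step 13 | (1R,2S)-2-[(tert-butyldimethylsilyl)oxy]-1-[(2S,3S)-2-[3,4-dimethoxy-5-(triisopropylsilyloxy)phenyl]-7-methoxy-3-methyl-2,3-dihydro-1-benzofuran-5-yl]propan-1-ol | COc1cc([C@H]2Oc3c(OC)cc([C@@H](O)[C@H](C)O[Si](C)(C)C(C)(C)C)cc3[C@@H]2C)cc(O[Si](C(C)C)(C(C)C)C(C)C)c1OC
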